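**Retrosynthetic overview**

- The target, (2S)-2,3-dihydroamentoflavone 7,4'-dimethyl ether, is traced back through removal of four O-benzyl groups and through C4=O ⇐ C4–OH ⇐ C4–OMe to a benzyl-protected 2,4-cis-4-methoxyflavan that already carries the flavone on ring B.
- Key disconnection: ring C of the flavanone half is opened at O1–C2 and C3–C4 by an inverse-demand hetero-Diels–Alder reaction. The heterodiene is a methoxy ortho-quinone methide made from a ring A salicylaldehyde and trimethyl orthoformate, the dienophile is a biaryl 4-methoxystyrene, and a confined chiral Brønsted acid sets C2.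
- Feature on which this rests: ring C is a pyran ring whose O1 and C4 both sit on the electron-rich, phloroglucinol-type ring A, and C2 bears ring B, whose 4'-OMe is para to C2. The matching styrene is therefore polarised for exactly this regiochemistry.
- The styrene comes from apigenin by tri-O-benzylation, C8 iodination, Suzuki coupling with 5-formyl-2-methoxyphenylboronic acid (the C8–C3' biaryl bond) and Wittig methylenation. The aldehyde comes from 2,4,6-trihydroxybenzaldehyde by 4-O-methylation and mono-O-benzylation.
- Ring order: the three rings of the flavone half are bought with apigenin, rings A and B of the flavanone half enter as arenes, and ring C of the flavanone half is the only ring made, in the key step.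

Key step: step 7

Assumption: the enantiomer of the confined imidodiphosphorimidate acid is chosen to give the (2S) product; the sense of induction is to be established on the first run.
Assumption: the C8–C3' biaryl axis is taken to rotate freely at room temperature, as the target carries no axial descriptor.

**Route**

Step 1
Reactants: 1 2,4,6-trihydroxybenzaldehyde
Product: 2 2,6-dihydroxy-4-methoxybenzaldehyde
Conditions: Me2SO4 (1.0 equiv), K2CO3 (1.0 equiv), acetone, 0 °C to rt
Reagents that add atoms: dimethyl sulfate, COS(=O)(=O)OC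
Why: Williamson O-methylation; the 4-OH is the most acidic hydroxyl and the only one not hydrogen-bonded to the formyl group, so one equivalent of base and electrophile should alkylate it selectively.

Step 2
Reactants: 2 2,6-dihydroxy-4-methoxybenzaldehyde
Product: 3 2-(benzyloxy)-6-hydroxy-4-methoxybenzaldehyde
Conditions: BnBr (1.05 equiv), K2CO3 (1.1 equiv), DMF, rt
Reagents that add atoms: benzyl bromide, BrCc1ccccc1
Why: Williamson O-benzylation; the two hydroxyls are equivalent by symmetry, and after the first alkylation the remaining one is locked in a hydrogen bond to the aldehyde and reacts much more slowly, so mono-benzylation should dominate.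

Step 3
Reactants: 4 apigenin
Product: 5 5,7-bis(benzyloxy)-2-[4-(benzyloxy)phenyl]-4H-chromen-4-one (apigenin tribenzyl ether)
Conditions: BnBr (4.5 equiv), K2CO3 (6 equiv), DMF, 80 °C
Reagents that add atoms: benzyl bromide, BrCc1ccccc1
Why: exhaustive Williamson O-benzylation; heat and excess reagent are used because the chelated 5-OH is the slowest to alkylate.

Step 4
Reactants: 5 apigenin tribenzyl ether
Product: 6 5,7-bis(benzyloxy)-2-[4-(benzyloxy)phenyl]-8-iodo-4H-chromen-4-one
Conditions: I2 (1.1 equiv), AgO2CCF3 (1.1 equiv), CH2Cl2, 0 °C to rt, dark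
Reagents that add atoms: iodine, II
Why: electrophilic aromatic iodination; fully O-alkylated 5,7-dioxygenated flavones react on ring A at C8 (para to the 5-oxygen), while C6 is shielded between two benzyloxy groups and ring B and C3 are deactivated by the pyranone.

Step 5
Reactants: 6 8-iodoapigenin tribenzyl ether; 7 5-formyl-2-methoxyphenylboronic acid
Product: 8 3-{5,7-bis(benzyloxy)-2-[4-(benzyloxy)phenyl]-4-oxo-4H-chromen-8-yl}-4-methoxybenzaldehyde
Conditions: 7 (1.5 equiv), Pd(OAc)2 (5 mol%), SPhos (10 mol%), K3PO4 (3 equiv), toluene/H2O 10:1, 90 °C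
Reagents that add atoms: none
Why: Suzuki–Miyaura coupling; the bulky electron-rich biarylphosphine should let palladium insert into the C8–I bond flanked by two oxygen substituents and couple the ortho-methoxy boronic acid, with the formyl group untouched.

Step 6
Reactants: 8 the biaryl aldehyde
Product: 9 5,7-bis(benzyloxy)-2-[4-(benzyloxy)phenyl]-8-(2-methoxy-5-vinylphenyl)-4H-chromen-4-one
Conditions: Ph3PCH3Br (1.3 equiv), KOtBu (1.25 equiv), THF, 0 °C; then 8, 0 °C to rt
Reagents that add atoms: methyltriphenylphosphonium bromide, C[P+](c1ccccc1)(c1ccccc1)c1ccccc1.[Br-]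
Why: Wittig methylenation; the aldehyde is far more electrophilic than the vinylogous-ester carbonyl of the flavone, and the base is kept in slight deficit to the phosphonium salt so that no free alkoxide meets the pyranone.

Step 7
Reactants: 3 2-(benzyloxy)-6-hydroxy-4-methoxybenzaldehyde; 9 the biaryl styrene; 10 trimethyl orthoformate
Product: 13 5,7-bis(benzyloxy)-2-[4-(benzyloxy)phenyl]-8-{5-[(2S,4S)-5-(benzyloxy)-4,7-dimethoxychroman-2-yl]-2-methoxyphenyl}-4H-chromen-4-one (2,4-cis), via dimethyl acetal 11 (not isolated), via methoxy ortho-quinone methide 12 (not isolated)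
Conditions: 9 (1.0 equiv), 10 (2.0 equiv), IDPi (confined imidodiphosphorimidate Brønsted acid, 5–10 mol%, the enantiomer that furnishes the (2S) flavan), CHCl3, −20 °C; 3 (1.3 equiv) added slowly
Reagents that add atoms: none
Why: Proposed new method: the acid turns 3 and 10 into acetal 11, which ionises to an aryl oxocarbenium ion whose phenol-deprotonated form is the methoxy ortho-quinone methide 12, held as a hydrogen-bonded ion pair with the chiral anion, and its heterodiene O=C8a–C4a=C4 adds to the vinyl group of 9 in an inverse-demand, asynchronous [4+2] cycloaddition. The closest known reactions are the achiral acid-promoted union of salicylaldehydes, orthoformates and styrenes to racemic 4-alkoxyflavans and chiral-acid cycloadditions of other ortho-quinone methides with styrenes. Ring C closes as a six-membered ring in this [4+2] mode, with C3–C4 forming first and the phenol oxygen then capturing the developing benzylic cation at C2 to make O1–C2. C2 is set by the confined chiral counter-anion, which leaves one face of the styrene open to the bound heterodiene, and C4 follows as cis from the endo transition state, a configuration that is erased later. The step needs regioselectivity, secured by the 4'-methoxy group para to the vinyl group stabilising positive charge at C2, and chemoselectivity for the alkene over arene C–H positions, secured because the only free ring A position of the flavone (C6) is deactivated by the pyranone carbonyl and flanked by two benzyloxy groups.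

Step 8
Reactants: 13 the 2,4-cis-4-methoxyflavan
Product: 14 5,7-bis(benzyloxy)-2-[4-(benzyloxy)phenyl]-8-{5-[(2S)-5-(benzyloxy)-4-hydroxy-7-methoxychroman-2-yl]-2-methoxyphenyl}-4H-chromen-4-one (mixture of C4 epimers)
Conditions: TsOH·H2O (0.2 equiv), THF/H2O 4:1, 0.01 M, rt
Reagents that add atoms: water, O
Why: SN1 solvolysis of a benzylic ether; the C4 cation is stabilised by O1, the 5-benzyloxy and the 7-methoxy groups and should form under mild acid and be captured by the large excess of water, while the far less stabilised C2–O1 bond stays intact so C2 is not touched.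

Step 9
Reactants: 14 the flavan-4-ol
Product: 15 5,7-bis(benzyloxy)-2-[4-(benzyloxy)phenyl]-8-{5-[(2S)-5-(benzyloxy)-7-methoxy-4-oxochroman-2-yl]-2-methoxyphenyl}-4H-chromen-4-one
Conditions: IBX (1.5 equiv), DMSO/THF 1:1, rt
Reagents that add atoms: none
Why: hypervalent-iodine (IBX) oxidation of a secondary benzylic alcohol; both C4 epimers converge on the ketone, and the non-basic medium avoids retro-oxa-Michael opening, so C2 keeps its configuration.

Step 10
Reactants: 15 the tetrabenzyl flavanone–flavone
Product: 16 5,7-dihydroxy-8-{5-[(2S)-5-hydroxy-7-methoxy-4-oxochroman-2-yl]-2-methoxyphenyl}-2-(4-hydroxyphenyl)-4H-chromen-4-one (target)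
Conditions: H2 (1 atm), 10% Pd/C, THF/MeOH 1:1, rt
Reagents that add atoms: none
Why: catalytic hydrogenolysis of four benzyl aryl ethers; these cleave much faster than the flavone C2=C3 bond, the aryl ketone or the cyclic C2–O1 ether are reduced, and the neutral medium should leave the (2S) centre of the 5-hydroxyflavanone unchanged.

**Compound list**

1 | 2,4,6-trihydroxybenzaldehyde | O=Cc1c(O)cc(O)cc1O | starting material
2 | 2,6-dihydroxy-4-methoxybenzaldehyde | COc1cc(O)c(C=O)c(O)c1 | intermediate
3 | 2-(benzyloxy)-6-hydroxy-4-methoxybenzaldehyde | COc1cc(O)c(C=O)c(OCc2ccccc2)c1 | intermediate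
4 | apigenin | O=c1cc(-c2ccc(O)cc2)oc2cc(O)cc(O)c12 | starting material
5 | 5,7-bis(benzyloxy)-2-[4-(benzyloxy)phenyl]-4H-chromen-4-one | O=c1cc(-c2ccc(OCc3ccccc3)cc2)oc2cc(OCc3ccccc3)cc(OCc3ccccc3)c12 | intermediate
6 | 5,7-bis(benzyloxy)-2-[4-(benzyloxy)phenyl]-8-iodo-4H-chromen-4-one | O=c1cc(-c2ccc(OCc3ccccc3)cc2)oc2c(I)c(OCc3ccccc3)cc(OCc3ccccc3)c12 | intermediate
7 | 5-formyl-2-methoxyphenylboronic acid | COc1ccc(C=O)cc1B(O)O | starting material
8 | 3-{5,7-bis(benzyloxy)-2-[4-(benzyloxy)phenyl]-4-oxo-4H-chromen-8-yl}-4-methoxybenzaldehyde | O=Cc1ccc(OC)c(-c3c(OCc6ccccc6)cc(OCc6ccccc6)c4c(=O)cc(-c5ccc(OCc6ccccc6)cc5)oc34)c1 | intermediate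
9 | 5,7-bis(benzyloxy)-2-[4-(benzyloxy)phenyl]-8-(2-methoxy-5-vinylphenyl)-4H-chromen-4-one | C=Cc1ccc(OC)c(-c3c(OCc6ccccc6)cc(OCc6ccccc6)c4c(=O)cc(-c5ccc(OCc6ccccc6)cc5)oc34)c1 | intermediate
10 | trimethyl orthoformate | COC(OC)OC | starting material
11 | 3-(benzyloxy)-2-(dimethoxymethyl)-5-methoxyphenol (dimethyl acetal, formed in the flask) | COc1cc(O)c(C(OC)OC)c(OCc2ccccc2)c1 | intermediate
12 | 5-(benzyloxy)-3-methoxy-6-(methoxymethylidene)cyclohexa-2,4-dien-1-one (methoxy ortho-quinone methide, formed in the flask, alkene geometry not defined) | COC=C1C(=O)C=C(OC)C=C1OCc1ccccc1 | intermediate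
13 | 5,7-bis(benzyloxy)-2-[4-(benzyloxy)phenyl]-8-{5-[(2S,4S)-5-(benzyloxy)-4,7-dimethoxychroman-2-yl]-2-methoxyphenyl}-4H-chromen-4-one (2,4-cis) | COc1cc(OCc2ccccc2)c2c(c1)O[C@H](c1ccc(OC)c(-c3c(OCc6ccccc6)cc(OCc6ccccc6)c4c(=O)cc(-c5ccc(OCc6ccccc6)cc5)oc34)c1)C[C@@H]2OC | intermediate
14 | 5,7-bis(benzyloxy)-2-[4-(benzyloxy)phenyl]-8-{5-[(2S)-5-(benzyloxy)-4-hydroxy-7-methoxychroman-2-yl]-2-methoxyphenyl}-4H-chromen-4-one (C4 epimer mixture) | COc1cc(OCc2ccccc2)c2c(c1)O[C@H](c1ccc(OC)c(-c3c(OCc6ccccc6)cc(OCc6ccccc6)c4c(=O)cc(-c5ccc(OCc6ccccc6)cc5)oc34)c1)CC2O | intermediate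
15 | 5,7-bis(benzyloxy)-2-[4-(benzyloxy)phenyl]-8-{5-[(2S)-5-(benzyloxy)-7-methoxy-4-oxochroman-2-yl]-2-methoxyphenyl}-4H-chromen-4-one | COc1cc(OCc2ccccc2)c2c(c1)O[C@H](c1ccc(OC)c(-c3c(OCc6ccccc6)cc(OCc6ccccc6)c4c(=O)cc(-c5ccc(OCc6ccccc6)cc5)oc34)c1)CC2=O | intermediate
16 | 5,7-dihydroxy-8-{5-[(2S)-5-hydroxy-7-methoxy-4-oxochroman-2-yl]-2-methoxyphenyl}-2-(4-hydroxyphenyl)-4H-chromen-4-one | COc1cc(O)c2c(c1)O[C@H](c1ccc(OC)c(-c3c(O)cc(O)c4c(=O)cc(-c5ccc(O)cc5)oc34)c1)CC2=O | target

**Step count and risks**

Total step count: 10. Longest linear sequence: 8 steps (apigenin 4 through steps 3, 4, 5, 6, 7, 8, 9 and 10 to 16).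

Steps most likely to fail:

1. Step 7 (key step). The confined acid may give poor enantiofacial control with a styrene this large. Its flavone carbonyl can also buffer the catalyst and slow the reaction. The oxocarbenium ion may instead attack the phloroglucinol-type ring of 3, 11 or 13 (Friedel–Crafts self-condensation), or the acid may oligomerise the styrene. Fallback by known chemistry, setting out from 8 and coming back at 15: commercial 1-(2,6-dihydroxy-4-methoxyphenyl)ethanone F1 is mono-benzylated (BnBr, K2CO3, DMF) to 1-[2-(benzyloxy)-6-hydroxy-4-methoxyphenyl]ethanone F2. Claisen–Schmidt condensation of F2 with 8 (KOH, EtOH/THF, rt) gives the (E)-2'-hydroxychalcone F3. NaOAc in hot EtOH closes ring C by intramolecular oxa-Michael addition to the racemic protected flavanone F4. Preparative HPLC on a polysaccharide chiral stationary phase then delivers 15, and the (2R)-enantiomer F5 is set aside; base reopens it to F3 for recycling.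

2. Step 8. Ionisation at C4 may lead to intermolecular Friedel–Crafts oligomerisation, because ring A of a second molecule can attack the C4 cation, or to proton loss giving the flav-3-ene; either erodes the yield before water captures the cation. Fallback, setting out from 13 and coming back at 15, bypassing 14: DDQ (1.2 equiv) in CH2Cl2 with pH 7 aqueous buffer at 0 °C abstracts hydride from the very electron-rich C4–H to give the methoxy-stabilised C4 oxocarbenium ion, which water converts directly into the ketone with loss of methanol. This is a known benzylic-ether oxidation and does not pass through the cation-prone flavan-4-ol.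

3. Step 10. Over-reduction may occur, either hydrogenolytic opening of the benzylic C2–O1 bond to a dihydrochalcone or saturation of the flavone C2=C3 bond, or the reaction may stall at partly benzylated stages. Fallback, setting out from 15 and coming back at 16: BCl3 with pentamethylbenzene as cation scavenger in CH2Cl2 at −78 °C cleaves the four benzyl ethers by Lewis-acid debenzylation. The aryl methyl ethers at C7 and C4', neither of them peri to a carbonyl, should survive at this temperature, and no reducing agent is present.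

**Further compounds**

F1 | step 7 | 1-(2,6-dihydroxy-4-methoxyphenyl)ethanone | COc1cc(O)c(C(C)=O)c(O)c1
F2 | step 7 | 1-[2-(benzyloxy)-6-hydroxy-4-methoxyphenyl]ethanone | COc1cc(O)c(C(C)=O)c(OCc2ccccc2)c1
F3 | step 7 | (E)-1-[2-(benzyloxy)-6-hydroxy-4-methoxyphenyl]-3-(3-{5,7-bis(benzyloxy)-2-[4-(benzyloxy)phenyl]-4-oxo-4H-chromen-8-yl}-4-methoxyphenyl)prop-2-en-1-one | COc1cc(O)c(C(=O)/C=C/c2ccc(OC)c(-c3c(OCc6ccccc6)cc(OCc6ccccc6)c4c(=O)cc(-c5ccc(OCc6ccccc6)cc5)oc34)c2)c(OCc2ccccc2)c1
F4 | step 7 | racemic 5,7-bis(benzyloxy)-2-[4-(benzyloxy)phenyl]-8-{5-[5-(benzyloxy)-7-methoxy-4-oxochroman-2-yl]-2-methoxyphenyl}-4H-chromen-4-one | COc1cc(OCc2ccccc2)c2c(c1)OC(c1ccc(OC)c(-c3c(OCc6ccccc6)cc(OCc6ccccc6)c4c(=O)cc(-c5ccc(OCc6ccccc6)cc5)oc34)c1)CC2=O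
F5 | step 7 | 5,7-bis(benzyloxy)-2-[4-(benzyloxy)phenyl]-8-{5-[(2R)-5-(benzyloxy)-7-methoxy-4-oxochroman-2-yl]-2-methoxyphenyl}-4H-chromen-4-one | COc1cc(OCc2ccccc2)c2c(c1)O[C@@H](c1ccc(OC)c(-c3c(OCc6ccccc6)cc(OCc6ccccc6)c4c(=O)cc(-c5ccc(OCc6ccccc6)cc5)oc34)c1)CC2=O
F0 | step 8 | none | none
F0 | step 10 | none | none
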